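**Retrosynthetic overview**
1. Target 18 ← C-desilylation ← ring B closed last by 5-exo bromoetherification of a (Z)-C7=C8 alkene by the C4 hydroxyl of ring A (sets C7 and C8).
2. (Z)-alkene ← C7≡C8 alkyne; the 3,5-dibromooxane (ring C) ← ring expansion of a 2-(1-bromopropyl)oxolane, formed by 5-exo bromoetherification of anti-bromohydrin 12 (key step, 1,2-oxygen shift).
3. 12 ← C8–C9 bond: lithium acetylide of ring A diyne 9 + (S)-2-bromohept-4-enal 11.
4. 9 ← oxocarbenium C-ethynylation of lactol acetate 7 ← anti-Markovnikov Wacker ← Brown alkoxyallylboration of 1 with 2.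
5. Rings are formed in the order A (oxolane), C (oxane, by oxolane ring expansion), B (second oxolane, closing the 2,5-dioxabicyclo[2.2.1]heptane).

Assumption: 1, 2, 8 and 10 are taken as commercially available; labels C1–C15 count along the carbon chain from the alkyne terminus.

**Step 1**
Reactants: 1 3-(trimethylsilyl)prop-2-ynal; 2 3-(methoxymethoxy)prop-1-ene
Product: 4 (3S,4S)-4-(methoxymethoxy)-1-(trimethylsilyl)hex-5-en-1-yn-3-ol, via alkoxyallylborane 3 (not isolated)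
Conditions: 2, s-BuLi, THF, −78 °C; (+)-Ipc2BOMe [from (−)-α-pinene]; BF3·OEt2; then 1, −78 °C, 3 h; HOCH2CH2NH2, rt
Reagents that add atoms: none
Why: Brown alkoxyallylboration, in which the (Z)-γ-alkoxyallylborane reacts through a closed chair transition state to give the syn product and the isopinocampheyl groups from (−)-α-pinene direct attack to the Re face of the ynal, setting C3 and C4 as (3S,4S).

**Step 2**
Reactants: 4 (3S,4S)-4-(methoxymethoxy)-1-(trimethylsilyl)hex-5-en-1-yn-3-ol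
Product: 6 (4S,5S)-4-(methoxymethoxy)-5-[(trimethylsilyl)ethynyl]oxolan-2-ol, via hydroxy aldehyde 5 (not isolated)
Conditions: PdCl2(PhCN)2 (10 mol %), CuCl2·2H2O (10 mol %), AgNO2 (5 mol %), O2 (1 atm), t-BuOH/MeNO2 15:1, rt
Reagents that add atoms: dioxygen, O=O
Why: Nitrite-modified aldehyde-selective (anti-Markovnikov) Wacker oxidation of the terminal alkene, favoured by the allylic ether oxygen, gives the γ-hydroxy aldehyde, which closes at once to the five-membered lactol (only the anomeric centre is new and it is lost later).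

**Step 3**
Reactants: 6 (4S,5S)-4-(methoxymethoxy)-5-[(trimethylsilyl)ethynyl]oxolan-2-ol
Product: 7 (4S,5S)-4-(methoxymethoxy)-5-[(trimethylsilyl)ethynyl]oxolan-2-yl acetate
Conditions: Ac2O, pyridine, DMAP (5 mol %), CH2Cl2, 0 °C
Reagents that add atoms: acetic anhydride, CC(=O)OC(C)=O
Why: Routine acylation of the anomeric hydroxyl installs the leaving group needed for oxocarbenium formation.

**Step 4**
Reactants: 7 (4S,5S)-4-(methoxymethoxy)-5-[(trimethylsilyl)ethynyl]oxolan-2-yl acetate; 8 potassium ethynyltrifluoroborate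
Product: 9 (2S,3S,5S)-5-ethynyl-3-(methoxymethoxy)-2-[(trimethylsilyl)ethynyl]oxolane
Conditions: 8 (2 equiv), BF3·OEt2 (2 equiv), MeCN, −40 → 0 °C
Reagents that add atoms: none
Why: Lewis-acid-promoted C-glycosylation-type alkynylation of the oxocarbenium ion by the alkynyldifluoroborane released from 8, in which the pseudoaxial C4 alkoxy group directs inside attack 1,3-cis (Woerpel model), so C6 is set (S) and ring A is all-cis.

**Step 5**
Reactants: 10 (E)-hept-4-enal
Product: 11 (2S,4E)-2-bromohept-4-enal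
Conditions: (S)-α,α-bis[3,5-bis(trifluoromethyl)phenyl]prolinol trimethylsilyl ether (20 mol %), 4,4-dibromo-2,6-di-tert-butylcyclohexa-2,5-dienone (1.0 equiv), PhCO2H (20 mol %), H2O (2 equiv), CH2Cl2/pentane 1:1, −40 °C; cold silica plug; used at once
Reagents that add atoms: 4,4-dibromo-2,6-di-tert-butylcyclohexa-2,5-dien-1-one, CC(C)(C)C1=CC(Br)(Br)C=C(C(C)(C)C)C1=O
Why: Enamine-catalysed α-bromination (Jørgensen type), in which the (S)-diarylprolinol silyl ether shields one enamine face so that Br+ is delivered to give the (S)-bromide at C10, the enamine being far more nucleophilic than the isolated alkene.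

**Step 6**
Reactants: 9 (2S,3S,5S)-5-ethynyl-3-(methoxymethoxy)-2-[(trimethylsilyl)ethynyl]oxolane; 11 (2S,4E)-2-bromohept-4-enal
Product: 12 (3R,4S,6E)-4-bromo-1-[(2S,4S,5S)-4-(methoxymethoxy)-5-[(trimethylsilyl)ethynyl]oxolan-2-yl]non-6-en-1-yn-3-ol
Conditions: 9, n-BuLi (1.0 equiv), THF, −78 °C; 11 (1.5 equiv), −78 °C, 20 min; AcOH quench at −78 °C
Reagents that add atoms: none
Why: Addition of the lithium acetylide to the α-bromoaldehyde under Cornforth (polar Felkin–Anh) control gives the 1,2-anti bromohydrin, setting C9 as (R) beside the (S)-C10 bromide, and the cold acidic quench prevents epoxide closure.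

**Step 7**
Reactants: 12 (3R,4S,6E)-4-bromo-1-[(2S,4S,5S)-4-(methoxymethoxy)-5-[(trimethylsilyl)ethynyl]oxolan-2-yl]non-6-en-1-yn-3-ol
Product: 14 (2S,3R,5S,6R)-3,5-dibromo-2-ethyl-6-({(2S,4S,5S)-4-(methoxymethoxy)-5-[(trimethylsilyl)ethynyl]oxolan-2-yl}ethynyl)oxane, via bromopropyl oxolane 13 (not isolated)
Conditions: recrystallised NBS (1.1 equiv), HFIP/CH2Cl2 1:1, −20 °C → rt; then Bu4NBr (10 mol %), 45 °C
Reagents that add atoms: N-bromosuccinimide, O=C1CCC(=O)N1Br
Why: Proposed new method: NBS in HFIP forms the bromonium ion of the (E)-alkene and the C9 hydroxyl captures it 5-exo through a chair-like transition state with the C9 alkynyl and C10 bromo groups pseudoequatorial (2,5-trans, 3,5-cis oxolane 13), after which HFIP ionises the exocyclic C13–Br bond with participation of the ring oxygen to a bicyclic epoxonium ion that the bromide shuttle opens at ring carbon C12, so a 1,2-oxygen shift with inversion at C12 and C13 expands the oxolane to the all-equatorial 3,5-dibromooxane (the direct 6-endo product of the same bromonium face is the same compound), the closest known reactions being 5-exo bromoetherification of 4-alkenols, the thermal isomerisation of 2-(1-haloalkyl)oxolanes to 3-halooxanes and the Nakata ring expansion of oxolanyl sulfonates.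

**Step 8**
Reactants: 14 (2S,3R,5S,6R)-3,5-dibromo-2-ethyl-6-({(2S,4S,5S)-4-(methoxymethoxy)-5-[(trimethylsilyl)ethynyl]oxolan-2-yl}ethynyl)oxane
Product: 15 (2S,3R,5S,6R)-3,5-dibromo-2-ethyl-6-[(Z)-2-{(2S,4S,5S)-4-(methoxymethoxy)-5-[(trimethylsilyl)ethynyl]oxolan-2-yl}ethenyl]oxane
Conditions: H2 (1 atm), Pd/CaCO3 poisoned with Pb(OAc)2 (5 wt % Pd), quinoline, EtOAc, rt, stopped at 1 equiv H2
Reagents that add atoms: none
Why: Lindlar semihydrogenation adds H2 syn to the C7≡C8 alkyne to give the (Z)-alkene, while the silyl-capped alkyne and the secondary bromides react much more slowly.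

**Step 9**
Reactants: 15 (2S,3R,5S,6R)-3,5-dibromo-2-ethyl-6-[(Z)-2-{(2S,4S,5S)-4-(methoxymethoxy)-5-[(trimethylsilyl)ethynyl]oxolan-2-yl}ethenyl]oxane
Product: 16 (2S,3S,5S)-5-{(Z)-2-[(2R,3S,5R,6S)-3,5-dibromo-6-ethyloxan-2-yl]ethenyl}-2-[(trimethylsilyl)ethynyl]oxolan-3-ol
Conditions: ZnBr2 (1 equiv), n-PrSH (2 equiv), CH2Cl2, 0 °C, 10 min
Reagents that add atoms: none
Why: Lewis-acid/thiol cleavage of the methoxymethyl acetal frees the C4 hydroxyl under conditions that leave the silylalkyne, the (Z)-alkene and the bromides untouched.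

**Step 10**
Reactants: 16 (2S,3S,5S)-5-{(Z)-2-[(2R,3S,5R,6S)-3,5-dibromo-6-ethyloxan-2-yl]ethenyl}-2-[(trimethylsilyl)ethynyl]oxolan-3-ol
Product: 17 (1S,3S,4S,6S)-3-{(R)-bromo[(2S,3S,5R,6S)-3,5-dibromo-6-ethyloxan-2-yl]methyl}-6-[(trimethylsilyl)ethynyl]-2,5-dioxabicyclo[2.2.1]heptane
Conditions: recrystallised NBS (1.2 equiv), MeCN, −20 → 0 °C, dark
Reagents that add atoms: N-bromosuccinimide, O=C1CCC(=O)N1Br
Why: 5-exo bromoetherification in which allylic 1,3-strain holds H6 in the plane of the (Z)-alkene so that the cis-disposed C4 hydroxyl attacks C7 from the C5 side anti to the bromonium ion, which closes ring B, sets C7 as (S) with the side chain exo and, by anti addition to the (Z)-alkene, sets C8 as (R).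

**Step 11**
Reactants: 17 (1S,3S,4S,6S)-3-{(R)-bromo[(2S,3S,5R,6S)-3,5-dibromo-6-ethyloxan-2-yl]methyl}-6-[(trimethylsilyl)ethynyl]-2,5-dioxabicyclo[2.2.1]heptane
Product: 18 (1S,3S,4S,6S)-3-{(R)-bromo[(2S,3S,5R,6S)-3,5-dibromo-6-ethyloxan-2-yl]methyl}-6-ethynyl-2,5-dioxabicyclo[2.2.1]heptane
Conditions: K2CO3 (0.2 equiv), MeOH, 0 °C → rt
Reagents that add atoms: none
Why: Base-catalysed methanolysis of the C(sp)–Si bond liberates the terminal alkyne without affecting the secondary bromides or any stereocentre.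

**Compound list**
1 | 3-(trimethylsilyl)prop-2-ynal | C[Si](C)(C)C#CC=O | starting material
2 | 3-(methoxymethoxy)prop-1-ene (allyl methoxymethyl ether) | C=CCOCOC | starting material
3 | [(Z)-3-(methoxymethoxy)prop-2-en-1-yl]diisopinocampheylborane, isopinocampheyl groups from (−)-α-pinene | COCO/C=C\CB([C@H]1C[C@H]2C[C@@H]([C@@H]1C)C2(C)C)[C@H]1C[C@H]2C[C@@H]([C@@H]1C)C2(C)C | intermediate
4 | (3S,4S)-4-(methoxymethoxy)-1-(trimethylsilyl)hex-5-en-1-yn-3-ol | C[Si](C)(C)C#C[C@H](O)[C@@H](OCOC)C=C | intermediate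
5 | (3S,4S)-4-hydroxy-3-(methoxymethoxy)-6-(trimethylsilyl)hex-5-ynal | C[Si](C)(C)C#C[C@H](O)[C@@H](OCOC)CC=O | intermediate
6 | (4S,5S)-4-(methoxymethoxy)-5-[(trimethylsilyl)ethynyl]oxolan-2-ol (anomer mixture) | C[Si](C)(C)C#C[C@@H]1OC(O)C[C@@H]1OCOC | intermediate
7 | (4S,5S)-4-(methoxymethoxy)-5-[(trimethylsilyl)ethynyl]oxolan-2-yl acetate (anomer mixture) | C[Si](C)(C)C#C[C@@H]1OC(OC(C)=O)C[C@@H]1OCOC | intermediate
8 | potassium ethynyltrifluoroborate | [K+].C#C[B-](F)(F)F | starting material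
9 | (2S,3S,5S)-5-ethynyl-3-(methoxymethoxy)-2-[(trimethylsilyl)ethynyl]oxolane (ring A, all-cis) | C[Si](C)(C)C#C[C@@H]1O[C@H](C#C)C[C@@H]1OCOC | intermediate
10 | (E)-hept-4-enal | CC/C=C/CCC=O | starting material
11 | (2S,4E)-2-bromohept-4-enal | CC/C=C/C[C@H](Br)C=O | intermediate
12 | (3R,4S,6E)-4-bromo-1-[(2S,4S,5S)-4-(methoxymethoxy)-5-[(trimethylsilyl)ethynyl]oxolan-2-yl]non-6-en-1-yn-3-ol | C[Si](C)(C)C#C[C@@H]1O[C@H](C#C[C@@H](O)[C@@H](Br)C/C=C/CC)C[C@@H]1OCOC | intermediate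
13 | (2R,3S,5S)-3-bromo-5-[(1R)-1-bromopropyl]-2-({(2S,4S,5S)-4-(methoxymethoxy)-5-[(trimethylsilyl)ethynyl]oxolan-2-yl}ethynyl)oxolane | C[Si](C)(C)C#C[C@@H]1O[C@H](C#C[C@H]2O[C@H]([C@H](Br)CC)C[C@@H]2Br)C[C@@H]1OCOC | intermediate
14 | (2S,3R,5S,6R)-3,5-dibromo-2-ethyl-6-({(2S,4S,5S)-4-(methoxymethoxy)-5-[(trimethylsilyl)ethynyl]oxolan-2-yl}ethynyl)oxane | C[Si](C)(C)C#C[C@@H]1O[C@H](C#C[C@H]2O[C@@H](CC)[C@H](Br)C[C@@H]2Br)C[C@@H]1OCOC | intermediate
15 | (2S,3R,5S,6R)-3,5-dibromo-2-ethyl-6-[(Z)-2-{(2S,4S,5S)-4-(methoxymethoxy)-5-[(trimethylsilyl)ethynyl]oxolan-2-yl}ethenyl]oxane | C[Si](C)(C)C#C[C@@H]1O[C@H](/C=C\[C@H]2O[C@@H](CC)[C@H](Br)C[C@@H]2Br)C[C@@H]1OCOC | intermediate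
16 | (2S,3S,5S)-5-{(Z)-2-[(2R,3S,5R,6S)-3,5-dibromo-6-ethyloxan-2-yl]ethenyl}-2-[(trimethylsilyl)ethynyl]oxolan-3-ol | C[Si](C)(C)C#C[C@@H]1O[C@H](/C=C\[C@H]2O[C@@H](CC)[C@H](Br)C[C@@H]2Br)C[C@@H]1O | intermediate
17 | (1S,3S,4S,6S)-3-{(R)-bromo[(2S,3S,5R,6S)-3,5-dibromo-6-ethyloxan-2-yl]methyl}-6-[(trimethylsilyl)ethynyl]-2,5-dioxabicyclo[2.2.1]heptane | C[Si](C)(C)C#C[C@@H]1O[C@H]2C[C@@H]1O[C@@H]2[C@@H](Br)[C@H]1O[C@@H](CC)[C@H](Br)C[C@@H]1Br | intermediate
18 | (1S,3S,4S,6S)-3-{(R)-bromo[(2S,3S,5R,6S)-3,5-dibromo-6-ethyloxan-2-yl]methyl}-6-ethynyl-2,5-dioxabicyclo[2.2.1]heptane (CNP0139964.1) | C#C[C@@H]1O[C@H]2C[C@@H]1O[C@@H]2[C@@H](Br)[C@H]1O[C@@H](CC)[C@H](Br)C[C@@H]1Br | target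

**Step count and risk**
Total steps: 11. Longest linear sequence: 10 (steps 1–4, then 6–11; step 5 is the one-step side branch).

Three steps most likely to fail:

Step 7 (the proposed ring-expanding bromoetherification). The risks are incomplete oxolane-to-oxane isomerisation and imperfect choice of alkene face. The fallback uses known chemistry (Shi epoxidation, acid-catalysed 5-exo epoxide opening, Nakata-type sulfonate ring expansion with bromide capture) and sets out from 12. Epoxidation of the (E)-alkene with the D-fructose-derived Shi ketone (1 equiv), KHSO5 (as 2KHSO5·KHSO4·K2SO4) and NaHCO3 at pH about 8 in MeCN/H2O at 0 °C gives the (12R,13R)-epoxy bromohydrin F2 by reagent control, the mild pH keeping the bromohydrin intact. CSA (10 mol %) in CH2Cl2 then closes the oxolanyl carbinol F3 by 5-exo opening with inversion at C12. Tf2O and 2,6-lutidine at −78 °C give the oxolanyl triflate F4, which is not isolated. Bu4NBr, with warming to 0 °C, triggers the same epoxonium ring expansion with inversion at C13 and C12, and the fallback comes back to the route at 14.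

Step 10 (closure of ring B). The risks are 6-endo attack at C8 giving the 2,6-dioxabicyclo[3.2.1]octane, and slow capture of a hindered bromonium ion. The fallback uses known chemistry and sets out from 14. Ruthenium-catalysed trans-hydrogenation ([Cp*RuCl(cod)] 5 mol %, H2 10 bar, CH2Cl2) gives the (E)-alkene F5. ZnBr2/n-PrSH removes the acetal to give the (E)-alkenol F6. Shi epoxidation with the same D-fructose-derived ketone gives the (7R,8S)-trans-epoxide F7. CSA closes ring B by 5-exo epoxide opening with inversion at C7, which is reliably exo-selective, and gives the bicyclic C8 carbinol F8. Bromination with inversion at C8 (CBr4, P(n-C8H17)3, toluene, 70 °C) comes back to the route at 17.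

Step 6 (Cornforth addition to the configurationally labile α-bromoaldehyde). The risk is a poor anti/syn ratio at C9; partial racemisation of 11 is a further risk that this fallback does not repair. The fallback uses known chemistry and sets out from 12 obtained as a C9-epimer mixture. Dess–Martin periodinane (NaHCO3, CH2Cl2, 0 °C) gives the α-bromo ynone F1. Reagent-controlled reduction with (S)-2-methyl-CBS-oxazaborolidine and catecholborane in toluene at −78 °C, the alkynyl group acting as the small substituent, sets C9 as (R) and comes back to the route at 12.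

**Further compounds**
F1 | step 6 | (4S,6E)-4-bromo-1-[(2S,4S,5S)-4-(methoxymethoxy)-5-[(trimethylsilyl)ethynyl]oxolan-2-yl]non-6-en-1-yn-3-one | C[Si](C)(C)C#C[C@@H]1O[C@H](C#CC(=O)[C@@H](Br)C/C=C/CC)C[C@@H]1OCOC
F2 | step 7 | (3R,4S)-4-bromo-5-[(2R,3R)-3-ethyloxiran-2-yl]-1-[(2S,4S,5S)-4-(methoxymethoxy)-5-[(trimethylsilyl)ethynyl]oxolan-2-yl]pent-1-yn-3-ol | C[Si](C)(C)C#C[C@@H]1O[C@H](C#C[C@@H](O)[C@@H](Br)C[C@H]2O[C@@H]2CC)C[C@@H]1OCOC
F3 | step 7 | (1R)-1-[(2S,4S,5R)-4-bromo-5-({(2S,4S,5S)-4-(methoxymethoxy)-5-[(trimethylsilyl)ethynyl]oxolan-2-yl}ethynyl)oxolan-2-yl]propan-1-ol | C[Si](C)(C)C#C[C@@H]1O[C@H](C#C[C@H]2O[C@H]([C@H](O)CC)C[C@@H]2Br)C[C@@H]1OCOC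
F4 | step 7 | (1R)-1-[(2S,4S,5R)-4-bromo-5-({(2S,4S,5S)-4-(methoxymethoxy)-5-[(trimethylsilyl)ethynyl]oxolan-2-yl}ethynyl)oxolan-2-yl]propyl trifluoromethanesulfonate | C[Si](C)(C)C#C[C@@H]1O[C@H](C#C[C@H]2O[C@H]([C@H](OS(=O)(=O)C(F)(F)F)CC)C[C@@H]2Br)C[C@@H]1OCOC
F5 | step 10 | (2S,3R,5S,6R)-3,5-dibromo-2-ethyl-6-[(E)-2-{(2S,4S,5S)-4-(methoxymethoxy)-5-[(trimethylsilyl)ethynyl]oxolan-2-yl}ethenyl]oxane | C[Si](C)(C)C#C[C@@H]1O[C@H](/C=C/[C@H]2O[C@@H](CC)[C@H](Br)C[C@@H]2Br)C[C@@H]1OCOC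
F6 | step 10 | (2S,3S,5S)-5-{(E)-2-[(2R,3S,5R,6S)-3,5-dibromo-6-ethyloxan-2-yl]ethenyl}-2-[(trimethylsilyl)ethynyl]oxolan-3-ol | C[Si](C)(C)C#C[C@@H]1O[C@H](/C=C/[C@H]2O[C@@H](CC)[C@H](Br)C[C@@H]2Br)C[C@@H]1O
F7 | step 10 | (2S,3S,5S)-5-{(2R,3S)-3-[(2R,3S,5R,6S)-3,5-dibromo-6-ethyloxan-2-yl]oxiran-2-yl}-2-[(trimethylsilyl)ethynyl]oxolan-3-ol | C[Si](C)(C)C#C[C@@H]1O[C@H]([C@H]2O[C@@H]2[C@H]2O[C@@H](CC)[C@H](Br)C[C@@H]2Br)C[C@@H]1O
F8 | step 10 | (S)-[(2R,3S,5R,6S)-3,5-dibromo-6-ethyloxan-2-yl]{(1S,3R,4S,6S)-6-[(trimethylsilyl)ethynyl]-2,5-dioxabicyclo[2.2.1]heptan-3-yl}methanol | C[Si](C)(C)C#C[C@@H]1O[C@H]2C[C@@H]1O[C@@H]2[C@H](O)[C@H]1O[C@@H](CC)[C@H](Br)C[C@@H]1Br
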